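The single carbocycle (C1 ring ketone, C2 benzoyl-bearing, C3 and C5 enol carbons, C4 gem-diprenyl, C6 prenyl-bearing) has alternating oxygenation, so C3–C4–C5 is a symmetrical 2,2-diprenylmalonyl unit and C2–C1–C6 the backbone of a γ-prenylated benzoylacetone. Everything rests on cutting C2–C3 and C5–C6. One [3+3] operation, the double C-acylation of a bis-silyl dienol ether by a malonyl dichloride, forms both bonds, closes the ring and installs the quaternary carbon C4 with every substituent in place. Its precursors are 2,2-diprenylmalonyl dichloride, which cannot form a ketene, and the bis(trimethylsilyl) dienol ether of the diketone; a methoxide quench removes silicon and funnels O-acylated isomers to the carbocycle.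

Key step: step 7

Assumption: the target is one tautomer of a rapidly equilibrating enolised β-triketone, and the route delivers that equilibrium mixture. The enol ether geometries of the silylated intermediates are drawn as the expected major isomers and have no bearing on the outcome, since both enol carbons end up as ring sp2 carbons.

Step 1
Reactants: 1 diethyl malonate; 2 prenyl bromide (1-bromo-3-methylbut-2-ene)
Product: 4 diethyl 2,2-bis(3-methylbut-2-enyl)propanedioate, via diethyl 2-(3-methylbut-2-enyl)propanedioate 3 (not isolated)
Conditions: NaH (2.3 equiv), 2 (2.2 equiv), THF, 0 °C → 50 °C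
Reagents that add atoms: none
Why: Twofold malonic ester alkylation, in which the sodium enolate displaces the primary allylic bromide by SN2 twice, the second time readily because prenyl bromide is an unhindered, activated electrophile; no stereocentre arises.

Step 2
Reactants: 4 diethyl 2,2-bis(3-methylbut-2-enyl)propanedioate
Product: 6 2,2-bis(3-methylbut-2-enyl)propanedioic acid, via dipotassium 2,2-bis(3-methylbut-2-enyl)propanedioate 5 (not isolated)
Conditions: KOH (6 equiv), EtOH/H2O 3:1, reflux; then 1 M HCl to pH 2 at 0 °C, extraction into EtOAc, concentration below 30 °C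
Reagents that add atoms: potassium hydroxide, [K+].[OH-]
Why: Saponification of a non-enolisable diester that can only hydrolyse, followed by cold and brief acidification so that neither decarboxylation nor acid-catalysed lactonisation onto a prenyl group should set in.

Step 3
Reactants: 6 2,2-bis(3-methylbut-2-enyl)propanedioic acid
Product: 7 2,2-bis(3-methylbut-2-enyl)propanedioyl dichloride
Conditions: 1-chloro-N,N,2-trimethylprop-1-en-1-amine (2.2 equiv), CH2Cl2, 0 °C → 20 °C; solvent and amide removed bulb-to-bulb at 0.05 mbar, used directly
Reagents that add atoms: 1-chloro-N,N,2-trimethylprop-1-en-1-amine, CC(C)=C(Cl)N(C)C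
Why: Acid-to-acid-chloride conversion with an α-chloroenamine runs through an acyloxyiminium chloride under neutral conditions, so no free HCl reaches the trisubstituted alkenes, and the quaternary α-carbon excludes ketene formation.

Step 4
Reactants: 8 benzoylacetone (1-phenylbutane-1,3-dione); 2 prenyl bromide
Product: 10 7-methyl-1-phenyloct-6-ene-1,3-dione, via dilithium 1-phenylbuta-1,3-diene-1,3-bis(olate) 9 (not isolated)
Conditions: LiN(iPr)2 (2.1 equiv), THF, −78 → 0 °C; then 2 (1.0 equiv), −78 → 0 °C; aq. NH4Cl
Reagents that add atoms: none
Why: γ-Alkylation of a β-diketone dianion, whose terminal carbanion is formed last and is the most nucleophilic site, so the allylic bromide should be taken up by SN2 at the former methyl carbon only.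

Step 5
Reactants: 10 7-methyl-1-phenyloct-6-ene-1,3-dione
Product: 11 (Z)-7-methyl-1-phenyl-3-(trimethylsilyloxy)octa-2,6-dien-1-one
Conditions: Me3SiCl (1.5 equiv), NEt3 (1.6 equiv), toluene, 20 °C; filtration under argon, concentration
Reagents that add atoms: chlorotrimethylsilane, C[Si](C)(C)Cl
Why: O-silylation of the hydrogen-bonded enol of a β-diketone gives the Z vinylogous silyl ester, and the regioisomer silylated at the benzoyl oxygen, if it forms, converges on the same dienol ether in step 6.

Step 6
Reactants: 11 (Z)-7-methyl-1-phenyl-3-(trimethylsilyloxy)octa-2,6-dien-1-one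
Product: 13 (1Z,3Z)-7-methyl-1-phenyl-1,3-bis(trimethylsilyloxy)octa-1,3,6-triene, via lithium dienolate of the mono-silyl ether 12 (not isolated)
Conditions: LiN(iPr)2 (1.2 equiv), THF, −78 °C; Me3SiCl (1.3 equiv), −78 → 20 °C; concentration, hexane, filtration under argon; used crude
Reagents that add atoms: chlorotrimethylsilane, C[Si](C)(C)Cl
Why: Kinetic γ-deprotonation of the vinylogous silyl ester gives an extended lithium dienolate that the hard silicon electrophile traps on oxygen, the standard two-stage preparation of 1,3-bis(silyloxy)-1,3-dienes from 1,3-diketones.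

Step 7
Reactants: 7 2,2-bis(3-methylbut-2-enyl)propanedioyl dichloride; 13 (1Z,3Z)-7-methyl-1-phenyl-1,3-bis(trimethylsilyloxy)octa-1,3,6-triene
Product: 16 2-benzoyl-3,5-dihydroxy-4,4,6-tris(3-methylbut-2-enyl)cyclohexa-2,5-dien-1-one, via acyclic keto acid chloride 14 (not isolated), via sodium enolate of the triketone 15 (not isolated)
Conditions: 13 (1.05 equiv) added over 2 h to 7, CH2Cl2 (0.05 M), −78 °C → 20 °C, argon; then NaOMe (5 equiv), MeOH, 0 → 20 °C; aq. citric acid to pH 3 at 0 °C
Reagents that add atoms: none
Why: The electron-rich terminal carbon of 13 (future C6) attacks one acid chloride of 7 in a Mukaiyama-type C-acylation with loss of Me3SiCl to give 14, whose remaining silyl enol ether carbon (future C2) then attacks the second acid chloride, again releasing Me3SiCl, so that bonds C5–C6 and C2–C3 form in one flask. The closest known reactions are the Effenberger annulation of enol ethers with malonyl dichlorides to cyclohexane-1,3,5-triones and the terminal C-acylation of 1,3-bis(silyloxy)-1,3-dienes by acid chlorides. The six-membered carbocycle closes in a 6-(enolexo)-exo-trig mode, the enol ether double bond C2=C(OSiMe3)Ph lying outside the ring being formed. No stereocentre is created, because C4 carries two identical prenyl groups and C2 and C6 end up as enol carbons. The step needs C- over O-acylation and cyclisation over oligomerisation: 7 has no α-hydrogen and so cannot react through a ketene, its gem-diprenyl carbon presses the chain ends together (Thorpe–Ingold effect), slow addition at moderate dilution keeps intermolecular coupling down, and the two COCl groups are equivalent, so no regiochemical question arises. The NaOMe quench converts the liberated Me3SiCl into MeOSiMe3 and NaCl before acid can cyclise prenyl groups onto enol oxygens, and it should convert an O-acylated enol lactone or an uncyclised ester by ring opening and Claisen (Dieckmann) closure into the enolate 15 of the strongly acidic β-triketone, the thermodynamic sink.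

Compound list
1 | diethyl malonate | CCOC(=O)CC(=O)OCC | starting material
2 | prenyl bromide (1-bromo-3-methylbut-2-ene) | CC(C)=CCBr | starting material
3 | diethyl 2-(3-methylbut-2-enyl)propanedioate (not isolated) | CCOC(=O)C(CC=C(C)C)C(=O)OCC | intermediate
4 | diethyl 2,2-bis(3-methylbut-2-enyl)propanedioate | CCOC(=O)C(CC=C(C)C)(CC=C(C)C)C(=O)OCC | intermediate
5 | dipotassium 2,2-bis(3-methylbut-2-enyl)propanedioate (not isolated) | [K+].[K+].CC(C)=CCC(CC=C(C)C)(C(=O)[O-])C(=O)[O-] | intermediate
6 | 2,2-bis(3-methylbut-2-enyl)propanedioic acid | CC(C)=CCC(CC=C(C)C)(C(=O)O)C(=O)O | intermediate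
7 | 2,2-bis(3-methylbut-2-enyl)propanedioyl dichloride | CC(C)=CCC(CC=C(C)C)(C(Cl)=O)C(Cl)=O | intermediate
8 | benzoylacetone (1-phenylbutane-1,3-dione) | CC(=O)CC(=O)c1ccccc1 | starting material
9 | dilithium 1-phenylbuta-1,3-diene-1,3-bis(olate) (not isolated) | [Li+].[Li+].C=C([O-])C=C([O-])c1ccccc1 | intermediate
10 | 7-methyl-1-phenyloct-6-ene-1,3-dione | CC(C)=CCCC(=O)CC(=O)c1ccccc1 | intermediate
11 | (Z)-7-methyl-1-phenyl-3-(trimethylsilyloxy)octa-2,6-dien-1-one | CC(C)=CCC/C(O[Si](C)(C)C)=C/C(=O)c1ccccc1 | intermediate
12 | lithium (1Z,3Z)-7-methyl-1-phenyl-3-(trimethylsilyloxy)octa-1,3,6-trien-1-olate (not isolated) | [Li+].CC(C)=CC/C=C(\O[Si](C)(C)C)/C=C(\[O-])c1ccccc1 | intermediate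
13 | (1Z,3Z)-7-methyl-1-phenyl-1,3-bis(trimethylsilyloxy)octa-1,3,6-triene | CC(C)=CC/C=C(\O[Si](C)(C)C)/C=C(\O[Si](C)(C)C)c1ccccc1 | intermediate
14 | (6Z)-2,2,4-tris(3-methylbut-2-enyl)-3,5-dioxo-7-phenyl-7-(trimethylsilyloxy)hept-6-enoyl chloride, racemic at C4 (not isolated) | CC(C)=CCC(C(=O)/C=C(\O[Si](C)(C)C)c1ccccc1)C(=O)C(CC=C(C)C)(CC=C(C)C)C(Cl)=O | intermediate
15 | sodium enolate of 2-benzoyl-3,5-dihydroxy-4,4,6-tris(3-methylbut-2-enyl)cyclohexa-2,5-dien-1-one (not isolated) | [Na+].CC(C)=CCC1=C([O-])C(CC=C(C)C)(CC=C(C)C)C(O)=C(C(=O)c2ccccc2)C1=O | intermediate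
16 | 2-benzoyl-3,5-dihydroxy-4,4,6-tris(3-methylbut-2-enyl)cyclohexa-2,5-dien-1-one | CC(C)=CCC1=C(O)C(CC=C(C)C)(CC=C(C)C)C(O)=C(C(=O)c2ccccc2)C1=O | target

Total step count: 7. Longest linear sequence: 4 steps (1, 2, 3, 7 or 4, 5, 6, 7).

Steps most likely to fail

Step 7. The ring may close through the C1 oxygen and not through C2. Two dienes may couple with one diacid chloride. The first acylation at the hindered acyl carbon may be slow; within the same approach, 0.1 equiv of Me3SiOTf would be tried. Acid set free before the quench may cyclise prenyl groups onto enol oxygens. If the methoxide treatment does not funnel the material to the carbocycle, the ring would be taken from an aromatic precursor. The fallback sets out from 2: 2,4,6-trihydroxybenzophenone F1, a purchased compound, would be C-prenylated three times with 2 (3.3 equiv) and NaOMe in MeOH at 0 °C. The third alkylation dearomatises the ring at an already prenylated carbon, the classical alkylative dearomatisation used for lupulone-type triprenyl acylphloroglucinols. Acidification to pH 3 and chromatography to remove di- and tetraprenylated material would return the route at 16.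

Step 6. γ-Deprotonation may be incomplete, silylation may occur at carbon, and the trimethylsilyl groups may be lost by hydrolysis during filtration and transfer. The fallback sets out from 10 and uses soft enolisation in one pot: Et3SiOTf (2.3 equiv) and NEt3 (2.6 equiv) in Et2O at 0 °C should give (1Z,3Z)-7-methyl-1-phenyl-1,3-bis(triethylsilyloxy)octa-1,3,6-triene F2. Its silyl groups are more robust, so it should tolerate a rapid filtration through NEt3-deactivated silica. F2 would take the place of 13 in step 7, and the route is rejoined at 16.

Step 3. Traces of acid may add to or lactonise the prenyl groups, the second hindered carboxyl may be activated incompletely, and material may be lost when the amide by-product is removed under heat. The fallback sets out from 6: silylation with tert-butyldimethylsilyl chloride and imidazole in DMF would give bis(tert-butyldimethylsilyl) 2,2-bis(3-methylbut-2-enyl)propanedioate F3. Treatment of this silyl ester with oxalyl chloride and catalytic DMF in CH2Cl2 at 0 → 20 °C should convert it into the acid chloride under neutral conditions with only volatile co-products. The route is rejoined at 7.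

Further compounds
F1 | step 7 | 2,4,6-trihydroxybenzophenone (purchased) | O=C(c1ccccc1)c1c(O)cc(O)cc1O
F2 | step 6 | (1Z,3Z)-7-methyl-1-phenyl-1,3-bis(triethylsilyloxy)octa-1,3,6-triene | CC(C)=CC/C=C(\O[Si](CC)(CC)CC)/C=C(\O[Si](CC)(CC)CC)c1ccccc1
F3 | step 3 | bis(tert-butyldimethylsilyl) 2,2-bis(3-methylbut-2-enyl)propanedioate | CC(C)=CCC(CC=C(C)C)(C(=O)O[Si](C)(C)C(C)(C)C)C(=O)O[Si](C)(C)C(C)(C)C
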